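**Retrosynthetic overview**

1. The target is reached by acid removal of a tert-butyl group (ring A) and a methoxymethyl group (ring B) from a bis(quinone), which comes from oxidation of a bis(4-silyloxyphenol).
2. Key disconnection: in each quinone ring the bond C1(=O)–C6(CH3). Ring numbering used throughout: C1 carbonyl flanked by C2–O and C6–CH3, C3 carries the chain, C4 is the second carbonyl, C5 carries the other oxygen. Both rings are closed at once by a two-fold thermal ring expansion of a mixed bis(4-alkenylcyclobutenone).
3. Enabling feature: each ring consists of a squarate-type four-carbon unit C1(=O)–C2(O)=C3(CH2)–C4(=O) joined to an enol-ether two-carbon unit C5(O)=C6(CH3). Ring A (OH on C2, OCH3 on C5) and ring B (OCH3 on C2, OH on C5) differ only in which oxygen is methylated, and this is encoded by the squarate ester (tert-butyl or methyl) and the enol ether (methyl or methoxymethyl).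
4. The bis(cyclobutenone) comes from a one-pot sequential 1,2-addition of a C14 chain (1-bromo-14-iodotetradecane; iodine–lithium, then bromine–lithium exchange) to two different O-silylated squarate mono-adducts, followed by trifluoroacetic anhydride.
5. Ring order: the two four-membered rings are bought as squarate esters; rings A and B are formed together in the key step.

Key step: step 9

Remark: the linker is read as an unbranched (CH2)14 chain; the target is achiral, and the quaternary cyclobutene carbons created on the way are racemic and are destroyed when the rings expand.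

**Route**

Step 1
Reactants: 1 allyl methyl ether (3-methoxyprop-1-ene)
Product: 2 (Z)-1-methoxyprop-1-ene
Conditions: KOtBu (0.2 equiv), DMSO, 25 °C; product distilled from the mixture
Reagents that add atoms: none
Why: base-mediated allyl-to-propenyl ether isomerization (1,3-prototropic shift through the cisoid potassium oxyallyl anion) should give the (Z)-enol ether under kinetic control.

Step 2
Reactants: 2 (Z)-1-methoxyprop-1-ene; 3 di-tert-butyl squarate (3,4-di-tert-butoxycyclobut-3-ene-1,2-dione)
Product: 6 2,3-di-tert-butoxy-4-[(tert-butyldimethylsilyl)oxy]-4-[(Z)-1-methoxyprop-1-en-1-yl]cyclobut-2-en-1-one, via lithiated enol ether 4 (not isolated), via lithium alkoxide 5 (not isolated)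
Conditions: t-BuLi, THF–pentane, −78 to −10 °C; 3, THF, −78 °C; TBSOTf, −78 to 0 °C
Reagents that add atoms: tert-butyldimethylsilyl trifluoromethanesulfonate (TBSOTf), CC(C)(C)[Si](C)(C)OS(=O)(=O)C(F)(F)F
Why: α-vinylic lithiation of an enol ether (as for methyl vinyl ether and dihydropyran) with retention of geometry, 1,2-addition of the alkenyllithium to one squarate carbonyl and O-silylation of the tertiary alkoxide should give the racemic mono-adduct, whose quaternary carbon is erased in step 9.

Step 3
Reactants: 7 allyl alcohol
Product: 8 allyl methoxymethyl ether (3-(methoxymethoxy)prop-1-ene)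
Conditions: MOMCl, iPr2NEt, CH2Cl2, 0 to 25 °C
Reagents that add atoms: chloromethyl methyl ether (MOMCl), COCCl
Why: O-alkylation of a primary alcohol with an α-chloro ether (acetal formation by SN1-type substitution) is routine.

Step 4
Reactants: 8 allyl methoxymethyl ether
Product: 9 (Z)-1-(methoxymethoxy)prop-1-ene
Conditions: KOtBu (0.2 equiv), DMSO, 25 °C
Reagents that add atoms: none
Why: the same base-mediated allyl-to-propenyl ether isomerization as in step 1 should give the (Z)-enol ether.

Step 5
Reactants: 9 (Z)-1-(methoxymethoxy)prop-1-ene; 10 dimethyl squarate (3,4-dimethoxycyclobut-3-ene-1,2-dione)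
Product: 13 4-[(tert-butyldimethylsilyl)oxy]-2,3-dimethoxy-4-[(Z)-1-(methoxymethoxy)prop-1-en-1-yl]cyclobut-2-en-1-one, via lithiated enol ether 11 (not isolated), via lithium alkoxide 12 (not isolated)
Conditions: sec-BuLi, THF, −78 °C; 10, THF, −78 °C; TBSOTf, −78 to 0 °C
Reagents that add atoms: tert-butyldimethylsilyl trifluoromethanesulfonate (TBSOTf), CC(C)(C)[Si](C)(C)OS(=O)(=O)C(F)(F)F
Why: chelation-assisted α-lithiation of the methoxymethyl enol ether (a known propanoyl anion equivalent), 1,2-addition to dimethyl squarate and O-silylation should give the racemic mono-adduct.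

Step 6
Reactants: 14 tetradecane-1,14-diol
Product: 15 14-bromotetradecan-1-ol
Conditions: 48% aq HBr (1.1 equiv), toluene, reflux
Reagents that add atoms: hydrogen bromide, Br
Why: SN2 monobromination of an α,ω-diol in the two-phase HBr–toluene system, in which the bromo alcohol is extracted into toluene, should disfavour the second substitution.

Step 7
Reactants: 15 14-bromotetradecan-1-ol
Product: 16 1-bromo-14-iodotetradecane
Conditions: PPh3, I2, imidazole, CH2Cl2, 0 to 25 °C
Reagents that add atoms: iodine, II
Why: Appel-type iodination through the alkoxyphosphonium iodide converts the primary alcohol to the iodide and leaves the primary bromide untouched.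

Step 8
Reactants: 16 1-bromo-14-iodotetradecane; 6 2,3-di-tert-butoxy-4-[(tert-butyldimethylsilyl)oxy]-4-[(Z)-1-methoxyprop-1-en-1-yl]cyclobut-2-en-1-one; 13 4-[(tert-butyldimethylsilyl)oxy]-2,3-dimethoxy-4-[(Z)-1-(methoxymethoxy)prop-1-en-1-yl]cyclobut-2-en-1-one
Product: 21 2-tert-butoxy-4-[(tert-butyldimethylsilyl)oxy]-3-{14-[4-[(tert-butyldimethylsilyl)oxy]-2-methoxy-4-[(Z)-1-(methoxymethoxy)prop-1-en-1-yl]-3-oxocyclobut-1-en-1-yl]tetradecyl}-4-[(Z)-1-methoxyprop-1-en-1-yl]cyclobut-2-en-1-one, via (14-bromotetradecyl)lithium 17 (not isolated), via bromo alkoxide 18 (not isolated), via lithio alkoxide 19 (not isolated), via bis-alkoxide 20 (not isolated)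
Conditions: t-BuLi (2.0 equiv), Et2O–pentane, −78 °C; 6 (0.95 equiv), Et2O, −78 °C; t-BuLi (2.1 equiv), −78 °C; 13, Et2O, −78 °C; (CF3CO)2O, −78 °C; aq NaHCO3, 0 °C
Reagents that add atoms: water, O
Why: iodine–lithium exchange is much faster than bromine–lithium exchange at −78 °C, so the chain should be lithiated first at the iodide end and add 1,2 to the ketone of 6, after which the bromide end is exchanged and adds to 13; O-trifluoroacetylation of the two tertiary alkoxides then triggers ionization to alkoxy-stabilized cyclobutenyl cations that collapse (loss of the tert-butyl group at one end, hydrolysis of the methoxy-oxocarbenium ion at the other) to the 2-alkoxy-3-alkyl-4-silyloxycyclobutenones, which is the known sequential squarate addition–transposition and gives 21 as a diastereomer mixture that converges in step 9.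

Step 9
Reactants: 21 mixed bis(4-alkenylcyclobutenone)
Product: 24 2-tert-butoxy-4-[(tert-butyldimethylsilyl)oxy]-3-{14-[6-[(tert-butyldimethylsilyl)oxy]-3-hydroxy-2-methoxy-5-(methoxymethoxy)-4-methylphenyl]tetradecyl}-5-methoxy-6-methylphenol, via bis(dienylketene) 22 (not isolated), via bis(cyclohexadienone) 23 (not isolated)
Conditions: degassed toluene (0.01 M), 110 °C; crude product taken directly into step 10
Reagents that add atoms: none
Why: Each cyclobutenone should undergo thermal conrotatory 4π ring opening with the silyloxy donor on C4 rotating outward and the 1-alkoxypropenyl group inward, giving a dienylketene whose ketene carbon (future C1) lies next to the propenyl terminus (future C6). Thermal 6π electrocyclization then forms the C1–C6 bond of ring A and, independently at the other chain end, the C1–C6 bond of ring B, and enolization of the two cyclohexa-2,4-dienones gives the fully substituted 4-silyloxyphenols. The closest known reaction type is the Moore ring expansion of 4-alkenyl-4-hydroxy- or 4-silyloxycyclobutenones to hydroquinones, here run twice in one molecule. Both six-membered carbocycles are closed by 6π-electrocyclic (disrotatory) ring closure of a dienylketene. No stereocentre survives, because the C6 stereocentres of the dienones are erased on aromatization and the racemic quaternary carbons of 21 become sp2. The step needs torquoselectivity in the ring opening, which the oxygen donor on C4 secures, and a defined substituent pattern on each ring, which is fixed by the positions already set in 21 (chain on C3, retained squarate oxygen on C2, enol-ether oxygen on C5, methyl on C6 trans to the ring so that only hydrogen points inward).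

Step 10
Reactants: 24 bis(4-silyloxyphenol)
Product: 25 2-tert-butoxy-5-methoxy-3-{14-[2-methoxy-5-(methoxymethoxy)-4-methyl-3,6-dioxocyclohexa-1,4-dien-1-yl]tetradecyl}-6-methylcyclohexa-2,5-diene-1,4-dione
Conditions: PhI(OAc)2 (2.2 equiv), MeCN–H2O, 0 °C
Reagents that add atoms: none
Why: two-electron oxidation of each para-silyloxyphenol (ligand exchange of the phenol on iodine, loss of iodobenzene, hydrolytic desilylation of the silyloxy-oxocarbenium ion) should give the para-quinone with all four ring oxygens retained.

Step 11
Reactants: 25 protected bis(quinone)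
Product: 26 2-hydroxy-3-[14-(5-hydroxy-2-methoxy-4-methyl-3,6-dioxocyclohexa-1,4-dien-1-yl)tetradecyl]-5-methoxy-6-methylcyclohexa-2,5-diene-1,4-dione (target)
Conditions: CF3CO2H, CH2Cl2, H2O (5 equiv), 0 to 25 °C
Reagents that add atoms: none
Why: acidolysis of the vinylogous tert-butyl ester on ring A (loss of isobutene) and of the vinylogous methoxymethyl ester on ring B should free both hydroxyquinones, while the vinylogous methyl esters should survive brief exposure to acid.

**Compound list**

1 | allyl methyl ether | C=CCOC | starting material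
2 | (Z)-1-methoxyprop-1-ene | C/C=C\OC | intermediate
3 | di-tert-butyl squarate | CC(C)(C)OC1=C(OC(C)(C)C)C(=O)C1=O | starting material
4 | [(Z)-1-methoxyprop-1-en-1-yl]lithium | C/C=C(\OC)[Li] | intermediate
5 | lithium 2,3-di-tert-butoxy-1-[(Z)-1-methoxyprop-1-en-1-yl]-4-oxocyclobut-2-en-1-olate | C/C=C(\OC)C1([O-])C(=O)C(OC(C)(C)C)=C1OC(C)(C)C.[Li+] | intermediate
6 | 2,3-di-tert-butoxy-4-[(tert-butyldimethylsilyl)oxy]-4-[(Z)-1-methoxyprop-1-en-1-yl]cyclobut-2-en-1-one | C/C=C(\OC)C1(O[Si](C)(C)C(C)(C)C)C(=O)C(OC(C)(C)C)=C1OC(C)(C)C | intermediate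
7 | allyl alcohol | C=CCO | starting material
8 | allyl methoxymethyl ether | C=CCOCOC | intermediate
9 | (Z)-1-(methoxymethoxy)prop-1-ene | C/C=C\OCOC | intermediate
10 | dimethyl squarate | COC1=C(OC)C(=O)C1=O | starting material
11 | [(Z)-1-(methoxymethoxy)prop-1-en-1-yl]lithium | C/C=C(\OCOC)[Li] | intermediate
12 | lithium 2,3-dimethoxy-1-[(Z)-1-(methoxymethoxy)prop-1-en-1-yl]-4-oxocyclobut-2-en-1-olate | C/C=C(\OCOC)C1([O-])C(=O)C(OC)=C1OC.[Li+] | intermediate
13 | 4-[(tert-butyldimethylsilyl)oxy]-2,3-dimethoxy-4-[(Z)-1-(methoxymethoxy)prop-1-en-1-yl]cyclobut-2-en-1-one | C/C=C(\OCOC)C1(O[Si](C)(C)C(C)(C)C)C(=O)C(OC)=C1OC | intermediate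
14 | tetradecane-1,14-diol | OCCCCCCCCCCCCCCO | starting material
15 | 14-bromotetradecan-1-ol | OCCCCCCCCCCCCCCBr | intermediate
16 | 1-bromo-14-iodotetradecane | BrCCCCCCCCCCCCCCI | intermediate
17 | (14-bromotetradecyl)lithium | [Li]CCCCCCCCCCCCCCBr | intermediate
18 | lithium alkoxide from 1,2-addition of 17 to 6 (bromide terminus) | C/C=C(\OC)C1(O[Si](C)(C)C(C)(C)C)C([O-])(CCCCCCCCCCCCCCBr)C(OC(C)(C)C)=C1OC(C)(C)C.[Li+] | intermediate
19 | the same alkoxide with a lithiated chain terminus | C/C=C(\OC)C1(O[Si](C)(C)C(C)(C)C)C([O-])(CCCCCCCCCCCCCC[Li])C(OC(C)(C)C)=C1OC(C)(C)C.[Li+] | intermediate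
20 | dilithium bis-alkoxide from addition of 19 to 13 | C/C=C(\OC)C1(O[Si](C)(C)C(C)(C)C)C([O-])(CCCCCCCCCCCCCCC2([O-])C(OC)=C(OC)C2(O[Si](C)(C)C(C)(C)C)/C(OCOC)=C/C)C(OC(C)(C)C)=C1OC(C)(C)C.[Li+].[Li+] | intermediate
21 | mixed bis(4-alkenylcyclobutenone) (name in step 8) | C/C=C(\OC)C1(O[Si](C)(C)C(C)(C)C)C(=O)C(OC(C)(C)C)=C1CCCCCCCCCCCCCCC2=C(OC)C(=O)C2(O[Si](C)(C)C(C)(C)C)/C(OCOC)=C/C | intermediate
22 | bis(dienylketene) from two-fold 4π ring opening | O=C=C(OC(C)(C)C)/C(=C(\C(OC)=C\C)O[Si](C)(C)C(C)(C)C)CCCCCCCCCCCCCC\C(=C(\C(OCOC)=C\C)O[Si](C)(C)C(C)(C)C)C(OC)=C=O | intermediate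
23 | bis(cyclohexa-2,4-dienone) from two-fold 6π closure | CC1C(=O)C(OC(C)(C)C)=C(CCCCCCCCCCCCCCC2=C(OC)C(=O)C(C)C(OCOC)=C2O[Si](C)(C)C(C)(C)C)C(O[Si](C)(C)C(C)(C)C)=C1OC | intermediate
24 | bis(4-silyloxyphenol) (name in step 9) | Cc1c(O)c(OC(C)(C)C)c(CCCCCCCCCCCCCCc2c(OC)c(O)c(C)c(OCOC)c2O[Si](C)(C)C(C)(C)C)c(O[Si](C)(C)C(C)(C)C)c1OC | intermediate
25 | protected bis(quinone) (name in step 10) | CC1=C(OC)C(=O)C(CCCCCCCCCCCCCCC2=C(OC)C(=O)C(C)=C(OCOC)C2=O)=C(OC(C)(C)C)C1=O | intermediate
26 | 2-hydroxy-3-[14-(5-hydroxy-2-methoxy-4-methyl-3,6-dioxocyclohexa-1,4-dien-1-yl)tetradecyl]-5-methoxy-6-methylcyclohexa-2,5-diene-1,4-dione | CC1=C(OC)C(=O)C(CCCCCCCCCCCCCCC2=C(OC)C(=O)C(C)=C(O)C2=O)=C(O)C1=O | target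

**Step count and risks**

Total step count: 11. Longest linear sequence: 7 steps (3, 4, 5, 8, 9, 10, 11).

Steps most likely to fail:

Step 8. The two halogen–lithium exchanges may not be cleanly separated in time (early exchange at the bromide end, or incomplete exchange of the bromide in the presence of the lithium alkoxide), which would give symmetrical double adducts and protonated chain ends; the enol ethers may also be C-trifluoroacetylated. The fallback gives up chemoselective sequencing for a statistical double addition. It sets out from 14: both hydroxyl groups are converted with PPh3, I2 and imidazole to 1,14-diiodotetradecane F1, which with t-BuLi (4 equiv, Et2O–pentane, −78 °C) gives tetradecane-1,14-diyldilithium F2. A 1:1 mixture of 6 and 13 is added, which should give 20 together with the two symmetrical bis-alkoxides in statistical proportion. Treatment with (CF3CO)2O and aq NaHCO3 as before returns to the route at 21, which is separated by chromatography from the two symmetrical bis(cyclobutenones).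

Step 9. One chain end may open with the alkenyl group rotating outward, the ketene may be intercepted or oligomerize before closure, or isobutene may be lost thermally before both rings have formed. The fallback uses the free-carbinol variant of the same ring expansion, which runs at lower temperature and gives free hydroquinones. It sets out from 21: desilylation with Bu4NF buffered with AcOH (THF, 0 °C) gives the bis(4-hydroxycyclobutenone) F3, thermolysis in benzene at 80 °C gives the free bis(hydroquinone) F4, and oxidation with Ag2O in Et2O returns to the route at 25.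

Step 2. α-Lithiation of the non-chelating methyl enol ether may be incomplete or may compete with allylic deprotonation. The fallback generates the same alkenyllithium by tin–lithium exchange. It sets out from 2: addition of Br2 (CH2Cl2, −78 °C) gives 1,2-dibromo-1-methoxypropane F5, and double dehydrobromination with NaNH2 in liquid NH3 gives 1-methoxyprop-1-yne F6. Hydrostannation with Bu3SnH and catalytic Pd(PPh3)4 should place tin on the oxygen-bearing carbon by syn addition and give (E)-tributyl(1-methoxyprop-1-en-1-yl)stannane F7. Exchange with n-BuLi (THF, −78 °C) returns to the route at 4, which is used with 3 and TBSOTf as in step 2.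

**Further compounds**

F1 | step 8 | 1,14-diiodotetradecane | ICCCCCCCCCCCCCCI
F2 | step 8 | tetradecane-1,14-diyldilithium | [Li]CCCCCCCCCCCCCC[Li]
F3 | step 9 | bis(4-hydroxycyclobutenone) (21 with both silyl groups removed) | C/C=C(\OC)C1(O)C(=O)C(OC(C)(C)C)=C1CCCCCCCCCCCCCCC2=C(OC)C(=O)C2(O)/C(OCOC)=C/C
F4 | step 9 | free bis(hydroquinone) (24 with both silyl groups replaced by hydrogen) | Cc1c(O)c(OC(C)(C)C)c(CCCCCCCCCCCCCCc2c(OC)c(O)c(C)c(OCOC)c2O)c(O)c1OC
F5 | step 2 | 1,2-dibromo-1-methoxypropane | CC(Br)C(Br)OC
F6 | step 2 | 1-methoxyprop-1-yne | CC#COC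
F7 | step 2 | (E)-tributyl(1-methoxyprop-1-en-1-yl)stannane | C/C=C(\OC)[Sn](CCCC)(CCCC)CCCC
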